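**Plateau ratio.** Target over starting material stands at 1.21 at 0.167 d in the spring run, but both earlier runs read 2.82 to 3.09 at 0.833 d and 3.00 d. Pooled, those readings give 2.99: the plateau ratio, target over starting material once the two move together, a quasi-equilibrium ratio.

| flask | starting material | remark | time |
|---|---|---|---|
| spring | 0.20 M | run made earlier |  |
| summer | 0.30 M | run made earlier |  |
| flask | 0.40 M |  | 15 d |

| run | time / d | target / % | starting material / % |
|---|---|---|---|
| spring | 0.167 | 19.6 | 16.2 |
| spring | 0.833 | 21.7 | 7.2 |
| spring | 3.00 | 20.9 | 7.4 |
| spring | 15.0 | 14.9 | 4.8 |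
| summer | 0.167 | 17.6 | 14.6 |
| summer | 0.833 | 21.0 | 6.8 |
| summer | 3.00 | 18.5 | 6.1 |
| summer | 15.0 | 13.0 | 2.9 |

(each reading ± 0.5 percentage points)

- the moment within 15 d at which there is most target
- the amount of target, in percent of the starting material charged, at that time

**Turning time.** In the spring run, the target readings climb while the ratio rises to the plateau, then fall with starting material, to 14.9 % at 15.0 d from 20.9 % at 3.00 d. This reckoning therefore puts the peak of the new flask near 0.833 d.

**Turning [starting material].** Between the runs at 0.20 M and 0.30 M, the reading of starting material at 0.833 d drops from 7.2 % to 6.8 %, each good to 0.5 percentage points. The same step up to 0.40 M reckons 6.40 % for the flask. The plateau ratio then gives 19.1 % target, and the balance of the charge leaves 74.5 % outside these two.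

**The forecast.** It says "The maximum therefore lies near the end of the fast phase" and gives 0.7 d (0.4 d to 1.4 d) and 19.8 % (18.3 % to 21.2 %), a target above this reckoning.

**Flask result.** The flask peaks at 0.702 d with 18.9 % target, against 19.1 % reckoned here.

    2 starting material → homo dimer (k = 0.494 L mol⁻¹ h⁻¹)
    starting material ⇌ target (K = 2.94, k = 0.293 h⁻¹)
    target ⇌ isomer of the product A (K = 1.50, k = 1.48 h⁻¹)
    isomer of the product A ⇌ isomer of the product B (K = 0.505, k = 0.0490 h⁻¹)
    isomer of the product B ⇌ starting material (k = 0.0769 h⁻¹)

**Ratio reused.** At that peak, homo dimer, which counts as two in every percentage, holds 31.6 % of the charge, and by 15.0 d it holds 61.5 %. The plateau ratio times the flask's 6.24 % starting material at the peak gives 18.7 % target, against 18.9 %. In the neighbour flask at 0.16 M, the 5.59 % starting material at 15.0 d gives 16.7 % target, against 16.7 %.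

The data were generated by integration for substances that don't exist, and the scatter is random.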